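**Strategy.** Everything rests on C5 of the isopropylcyclohexane ring (ring carbons C1–C6: C1 isopropyl, C4 carbinol, C6 side chain): it bears the exocyclic lactone carbonyl and sits beside C6, whose acrylate arm ends in the oxepinone oxygen. That carbonyl carbon is therefore kept as the ring ketone of a cycloheptanone. In one operation, photochemical Wolff rearrangement of the α-diazo ketone contracts the seven-membered carbocycle to the cyclohexane, turns the ketone into a ketene on C5, and lets the side-chain hydroxyl capture it, which closes the seven-membered lactone and sets C5. The precursor is a fully substituted 2-diazocycloheptanone that already carries the second terpenoid half as its ester.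

Key step: step 22

Assumption: the prolinol ether of step 2 and the oxazaborolidinium salt of step 15 follow their accepted facial-selectivity models; if either gave the antipode, its mirror-image catalyst would be used and nothing else would change.

**Left half (steps 1–10)**

Step 1
Reactants: 1 2-[(tert-butyldimethylsilyl)oxy]-N-methoxy-N-methylacetamide
Product: 2 1-[(tert-butyldimethylsilyl)oxy]but-3-en-2-one
Conditions: CH2=CHMgBr, THF, −78 to 0 °C; inverse quench into cold 1 M HCl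
Reagents that add atoms: vinylmagnesium bromide, C=C[Mg]Br
Why: Weinreb ketone synthesis, in which the chelated tetrahedral adduct stops at the ketone and the cold acidic quench keeps the released amine from adding to the enone.

Step 2
Reactants: 2 1-[(tert-butyldimethylsilyl)oxy]but-3-en-2-one; 3 3-methylbutanal
Product: 4 (2R)-6-[(tert-butyldimethylsilyl)oxy]-5-oxo-2-(propan-2-yl)hexanal
Conditions: (R)-2-[methoxy(diphenyl)methyl]pyrrolidine (10 mol%), ethyl 3,4-dihydroxybenzoate (20 mol%), neat, 4 °C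
Reagents that add atoms: none
Why: Enamine-catalysed asymmetric Michael addition of an aldehyde to a vinyl ketone, in which the diarylmethyl ether shields one face of the E-enamine so that the isopropyl-bearing centre (later C1) should form as R.

Step 3
Reactants: 4 (2R)-6-[(tert-butyldimethylsilyl)oxy]-5-oxo-2-(propan-2-yl)hexanal
Product: 6 (5R)-2-methylidene-5-(propan-2-yl)hept-6-en-1-ol, via silyl ether 5 (not isolated)
Conditions: Zn, CH2Br2, TiCl4, THF/CH2Cl2, 0 °C to rt; aqueous work-up; then Bu4NF, THF, 0 °C; aq. NH4Cl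
Reagents that add atoms: dibromomethane, BrCBr
Why: Lombardo methylenation converts both the aldehyde and the ketone into terminal alkenes under non-basic conditions, so the α-stereocentre should not epimerise, and fluoride then frees the allylic alcohol needed for the directed epoxidation.

Step 4
Reactants: 6 (5R)-2-methylidene-5-(propan-2-yl)hept-6-en-1-ol
Product: 7 {(2S)-2-[(3R)-3-(propan-2-yl)pent-4-en-1-yl]oxiran-2-yl}methanol
Conditions: Ti(OiPr)4 (10 mol%), L-(+)-diisopropyl tartrate (12 mol%), tBuOOH, 4 Å molecular sieves, CH2Cl2, −20 °C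
Reagents that add atoms: tert-butyl hydroperoxide, CC(C)(C)OO
Why: Sharpless asymmetric epoxidation touches only the allylic-alcohol alkene, and the L-tartrate should deliver oxygen to the face that gives the (S)-epoxide, which fixes the quaternary carbinol centre (later C4) by reagent control.

Step 5
Reactants: 7 {(2S)-2-[(3R)-3-(propan-2-yl)pent-4-en-1-yl]oxiran-2-yl}methanol
Product: 8 (2R)-2-[(3R)-3-(propan-2-yl)pent-4-en-1-yl]oxirane-2-carbaldehyde
Conditions: Dess–Martin periodinane, NaHCO3, CH2Cl2, 0 °C to rt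
Reagents that add atoms: none
Why: Dess–Martin oxidation of a primary alcohol to an aldehyde that has no α-hydrogen and so cannot epimerise.

Step 6
Reactants: 8 (2R)-2-[(3R)-3-(propan-2-yl)pent-4-en-1-yl]oxirane-2-carbaldehyde
Product: 9 1-{(2R)-2-[(3R)-3-(propan-2-yl)pent-4-en-1-yl]oxiran-2-yl}prop-2-en-1-ol (both carbinol epimers)
Conditions: CH2=CHMgBr, THF, −78 °C; aq. NH4Cl
Reagents that add atoms: vinylmagnesium bromide, C=C[Mg]Br
Why: Grignard 1,2-addition to the aldehyde is faster than epoxide opening at low temperature, and the new carbinol centre need not be controlled because step 8 oxidises it.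

Step 7
Reactants: 9 1-{(2R)-2-[(3R)-3-(propan-2-yl)pent-4-en-1-yl]oxiran-2-yl}prop-2-en-1-ol
Product: 10 (3R,7R)-7-(propan-2-yl)-1-oxaspiro[2.6]non-5-en-4-ol (both C4 epimers)
Conditions: second-generation Grubbs catalyst (5 mol%), CH2Cl2 (0.005 M), 40 °C
Reagents that add atoms: none
Why: Ring-closing metathesis of the two terminal alkenes should close the cycloheptene with loss of ethene and without touching a stereocentre.

Step 8
Reactants: 10 (3R,7R)-7-(propan-2-yl)-1-oxaspiro[2.6]non-5-en-4-ol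
Product: 11 (3R,7R)-7-(propan-2-yl)-1-oxaspiro[2.6]non-5-en-4-one
Conditions: Dess–Martin periodinane, NaHCO3, CH2Cl2, 0 °C to rt
Reagents that add atoms: none
Why: Dess–Martin oxidation of the allylic alcohol gives the enone and removes the uncontrolled carbinol centre.

Step 9
Reactants: 11 (3R,7R)-7-(propan-2-yl)-1-oxaspiro[2.6]non-5-en-4-one
Product: 12 (3R,6R,7R)-6-ethenyl-7-(propan-2-yl)-1-oxaspiro[2.6]nonan-4-one
Conditions: CH2=CHMgBr, CuI (10 mol%), THF, −78 to −40 °C; aq. NH4Cl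
Reagents that add atoms: vinylmagnesium bromide, C=C[Mg]Br
Why: Copper-catalysed conjugate addition of the vinyl Grignard reagent should occur anti to the neighbouring isopropyl group, as in 4-substituted cycloalkenones, which sets the future C6 trans to C1 by substrate control.

Step 10
Reactants: 12 (3R,6R,7R)-6-ethenyl-7-(propan-2-yl)-1-oxaspiro[2.6]nonan-4-one; 13 tert-butyl 2-(hydroxymethyl)prop-2-enoate
Product: 14 tert-butyl (2E)-2-(hydroxymethyl)-3-[(3R,6S,7R)-4-oxo-7-(propan-2-yl)-1-oxaspiro[2.6]nonan-6-yl]prop-2-enoate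
Conditions: second-generation Hoveyda–Grubbs catalyst (10 mol%), 13 (8 equiv), CH2Cl2, 40 °C
Reagents that add atoms: none
Why: Olefin cross-metathesis of the terminal vinyl group with the 1,1-disubstituted acrylate should give the trisubstituted enoate under thermodynamic control, with the ester trans and the hydroxymethyl group cis to the ring carbon, as the later lactone closure requires.

**Right half (steps 11–18)**

Step 11
Reactants: 15 methyl (triphenyl-λ5-phosphanylidene)acetate; 16 (chloromethoxy)tri(propan-2-yl)silane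
Product: 18 methyl 2-(triphenyl-λ5-phosphanylidene)-3-{[tri(propan-2-yl)silyl]oxy}propanoate, via phosphonium chloride 17 (not isolated)
Conditions: 15 (2.1 equiv), 16 (1 equiv), toluene, rt to 50 °C; filtration of the precipitated salt
Reagents that add atoms: none
Why: C-alkylation of a stabilised phosphorus ylide by a reactive α-chloro ether, followed by transylidation in which the second equivalent of 15 deprotonates the new phosphonium salt.

Step 12
Reactants: 18 methyl 2-(triphenyl-λ5-phosphanylidene)-3-{[tri(propan-2-yl)silyl]oxy}propanoate; 19 (2E)-3-(4,4,5,5-tetramethyl-1,3,2-dioxaborolan-2-yl)prop-2-enal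
Product: 20 methyl (2E,4E)-5-(4,4,5,5-tetramethyl-1,3,2-dioxaborolan-2-yl)-2-({[tri(propan-2-yl)silyl]oxy}methyl)penta-2,4-dienoate
Conditions: toluene, 60 °C
Reagents that add atoms: none
Why: Wittig olefination with an α-substituted stabilised ylide should place the ester trans to the new β-substituent (2E), and the boronate and the 4E alkene are not affected.

Step 13
Reactants: 21 2-bromoprop-2-en-1-ol
Product: 22 [(2-bromoprop-2-en-1-yl)oxy](tert-butyl)dimethylsilane
Conditions: tBuMe2SiCl, imidazole, DMF, rt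
Reagents that add atoms: tert-butyldimethylsilyl chloride, CC(C)(C)[Si](C)(C)Cl
Why: Standard silylation of a primary alcohol, needed because a free hydroxyl would quench the Lewis acid of step 15.

Step 14
Reactants: 20 methyl (2E,4E)-5-(4,4,5,5-tetramethyl-1,3,2-dioxaborolan-2-yl)-2-({[tri(propan-2-yl)silyl]oxy}methyl)penta-2,4-dienoate; 22 [(2-bromoprop-2-en-1-yl)oxy](tert-butyl)dimethylsilane
Product: 23 methyl (2E,4E)-6-({[tert-butyl(dimethyl)silyl]oxy}methyl)-2-({[tri(propan-2-yl)silyl]oxy}methyl)hepta-2,4,6-trienoate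
Conditions: Pd(PPh3)4 (5 mol%), K3PO4 (2 M aq.), THF, 45 °C
Reagents that add atoms: none
Why: Suzuki–Miyaura coupling of an alkenyl boronate with an alkenyl bromide proceeds with retention of both alkene geometries and should give the 2-substituted (E)-1,3-diene terminus.

Step 15
Reactants: 23 methyl (2E,4E)-6-({[tert-butyl(dimethyl)silyl]oxy}methyl)-2-({[tri(propan-2-yl)silyl]oxy}methyl)hepta-2,4,6-trienoate; 24 but-3-en-2-one
Product: 25 methyl (2E)-3-[(1R,6R)-6-acetyl-3-({[tert-butyl(dimethyl)silyl]oxy}methyl)cyclohex-2-en-1-yl]-2-({[tri(propan-2-yl)silyl]oxy}methyl)prop-2-enoate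
Conditions: (S)-α,α-diphenylprolinol-derived B-(2-methylphenyl)oxazaborolidine, HN(SO2CF3)2 (20 mol% each), CH2Cl2, −78 to −40 °C
Reagents that add atoms: none
Why: Oxazaborolidinium-catalysed enantioselective Diels–Alder reaction at the electron-richer terminal diene, in which the ortho/para rule places the acetyl group next to the acrylate-bearing carbon, the endo transition state of the (E)-diene sets the two new centres cis, and the catalyst fixes their absolute sense.

Step 16
Reactants: 25 methyl (2E)-3-[(1R,6R)-6-acetyl-3-({[tert-butyl(dimethyl)silyl]oxy}methyl)cyclohex-2-en-1-yl]-2-({[tri(propan-2-yl)silyl]oxy}methyl)prop-2-enoate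
Product: 26 methyl (2E)-3-[(1R,6R)-3-({[tert-butyl(dimethyl)silyl]oxy}methyl)-6-(prop-1-en-2-yl)cyclohex-2-en-1-yl]-2-({[tri(propan-2-yl)silyl]oxy}methyl)prop-2-enoate
Conditions: Zn, CH2Br2, TiCl4, THF/CH2Cl2, 0 °C to rt
Reagents that add atoms: dibromomethane, BrCBr
Why: Lombardo methylenation is selective for the ketone over the ester and is non-basic, so the epimerisable cis centre α to the acetyl group should be kept.

Step 17
Reactants: 26 methyl (2E)-3-[(1R,6R)-3-({[tert-butyl(dimethyl)silyl]oxy}methyl)-6-(prop-1-en-2-yl)cyclohex-2-en-1-yl]-2-({[tri(propan-2-yl)silyl]oxy}methyl)prop-2-enoate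
Product: 27 methyl (2E)-3-[(1R,6S)-3-({[tert-butyl(dimethyl)silyl]oxy}methyl)-6-(propan-2-yl)cyclohex-2-en-1-yl]-2-({[tri(propan-2-yl)silyl]oxy}methyl)prop-2-enoate
Conditions: H2 (1 atm), RhCl(PPh3)3 (5 mol%), benzene, rt
Reagents that add atoms: none
Why: Homogeneous hydrogenation with Wilkinson's catalyst reduces the 1,1-disubstituted isopropenyl alkene far faster than the two trisubstituted alkenes, as in the carvone-to-dihydrocarvone reduction, and creates no new stereocentre.

Step 18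
Reactants: 27 methyl (2E)-3-[(1R,6S)-3-({[tert-butyl(dimethyl)silyl]oxy}methyl)-6-(propan-2-yl)cyclohex-2-en-1-yl]-2-({[tri(propan-2-yl)silyl]oxy}methyl)prop-2-enoate
Product: 28 (2E)-3-[(1R,6S)-3-({[tert-butyl(dimethyl)silyl]oxy}methyl)-6-(propan-2-yl)cyclohex-2-en-1-yl]-2-({[tri(propan-2-yl)silyl]oxy}methyl)prop-2-enoic acid
Conditions: LiOH, THF/MeOH/H2O, 0 °C to rt; then 1 M HCl to pH 4
Reagents that add atoms: lithium hydroxide, [Li+].[OH-]
Why: Saponification of the methyl ester, during which both silyl ethers and the hindered trisubstituted enoate should survive.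

**Union and endgame (steps 19–23)**

Step 19
Reactants: 14 tert-butyl (2E)-2-(hydroxymethyl)-3-[(3R,6S,7R)-4-oxo-7-(propan-2-yl)-1-oxaspiro[2.6]nonan-6-yl]prop-2-enoate; 28 (2E)-3-[(1R,6S)-3-({[tert-butyl(dimethyl)silyl]oxy}methyl)-6-(propan-2-yl)cyclohex-2-en-1-yl]-2-({[tri(propan-2-yl)silyl]oxy}methyl)prop-2-enoic acid
Product: 29 {(1R,4S,5R)-4-[(1E)-3-tert-butoxy-2-(hydroxymethyl)-3-oxoprop-1-en-1-yl]-1-hydroxy-2-oxo-5-(propan-2-yl)cycloheptyl}methyl ester of acid 28
Conditions: 28 (1.3 equiv), Cs2CO3 (0.3 equiv), DMF, 50 °C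
Reagents that add atoms: none
Why: Base-catalysed SN2 opening of the 2,2-disubstituted epoxide by the carboxylate at its unhindered CH2 terminus joins the two halves as the ester and frees the tertiary alcohol without touching the carbinol configuration.

Step 20
Reactants: 29 {(1R,4S,5R)-4-[(1E)-3-tert-butoxy-2-(hydroxymethyl)-3-oxoprop-1-en-1-yl]-1-hydroxy-2-oxo-5-(propan-2-yl)cycloheptyl}methyl ester of acid 28
Product: 31 {(1R,4S,5R)-4-[(1E)-3-tert-butoxy-2-(hydroxymethyl)-3-oxoprop-1-en-1-yl]-2-oxo-5-(propan-2-yl)-1-[(triethylsilyl)oxy]cycloheptyl}methyl ester of acid 28, via bis(triethylsilyl) ether 30 (not isolated)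
Conditions: Et3SiOTf (2.5 equiv), 2,6-lutidine, CH2Cl2, −78 °C; then PPTS, MeOH, 0 °C
Reagents that add atoms: triethylsilyl trifluoromethanesulfonate, CC[Si](CC)(CC)OS(=O)(=O)C(F)(F)F
Why: Silyl triflate protects the hindered tertiary alcohol, and mild acid methanolysis then removes only the primary allylic triethylsilyl ether, leaving the tertiary triethylsilyl, tert-butyldimethylsilyl and triisopropylsilyl ethers.

Step 21
Reactants: 31 {(1R,4S,5R)-4-[(1E)-3-tert-butoxy-2-(hydroxymethyl)-3-oxoprop-1-en-1-yl]-2-oxo-5-(propan-2-yl)-1-[(triethylsilyl)oxy]cycloheptyl}methyl ester of acid 28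
Product: 33 {(1R,4S,5R)-4-[(1E)-3-tert-butoxy-2-(hydroxymethyl)-3-oxoprop-1-en-1-yl]-3-diazo-2-oxo-5-(propan-2-yl)-1-[(triethylsilyl)oxy]cycloheptyl}methyl ester of acid 28, via trifluoroacetyl ketone 32 (not isolated)
Conditions: LiN(SiMe3)2 (2.2 equiv), THF, −78 °C; CF3CO2CH2CF3 (2.5 equiv); then CH3SO2N3, Et3N, H2O, MeCN, rt; aq. NH4Cl
Reagents that add atoms: methanesulfonyl azide, CS(=O)(=O)N=[N+]=[N-]
Why: Detrifluoroacetylative diazo transfer (Danheiser procedure) can act only at the single enolisable α-methylene of the ketone, while the primary hydroxyl is trifluoroacetylated in passing and released again in the aqueous amine stage.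

Step 22
Reactants: 33 {(1R,4S,5R)-4-[(1E)-3-tert-butoxy-2-(hydroxymethyl)-3-oxoprop-1-en-1-yl]-3-diazo-2-oxo-5-(propan-2-yl)-1-[(triethylsilyl)oxy]cycloheptyl}methyl ester of acid 28
Product: 35 tert-butyl (5aS,6R,9S,9aS)-9-(acyloxymethyl)-1-oxo-6-(propan-2-yl)-9-[(triethylsilyl)oxy]-1,3,5a,6,7,8,9,9a-octahydro-2-benzoxepine-4-carboxylate (acyl = acyl group of acid 28), via ketene 34 (not isolated)
Conditions: hν (365 nm), dry toluene (0.002 M), 20 °C
Reagents that add atoms: none
Why: Irradiation expels N2 from the s-Z-locked cyclic α-diazo ketone while the quaternary carbinol carbon C4 shifts with retention from the carbonyl carbon to the diazo carbon, so the seven-membered carbocycle contracts to the cyclohexane C1–C6 and the former ring carbonyl becomes an exocyclic ketene on the new C5 (photochemical Wolff rearrangement; closest precedent: ring contraction of 2-diazocycloalkanones with capture of the ketene by a hydroxyl group). The primary allylic hydroxyl of the C6 side chain, held cis to C6 by the enoate geometry, adds to the ketene carbonyl in a 7-exo-dig closure that forms the oxepinone, whereas the cyclohexane arises by the 1,2-shift and not by a closure. The ester enol so formed should be protonated at C5 along the axial direction, on the face opposite the axial C4–CH2O substituent, which gives the trans-diequatorial ring fusion that is also the thermodynamic one. C1, C4 and C6 pass through unchanged because only the C4–C(=O) bond migrates. The step needs concerted migration to outrun 1,2-hydride shift from C6–H, which the locked s-Z geometry and direct excitation should secure, and capture by the right hydroxyl, which high dilution and the silyl ethers on the tertiary alcohol and on both hydroxyls of the other half should secure.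

Step 23
Reactants: 35 tert-butyl (5aS,6R,9S,9aS)-9-(acyloxymethyl)-1-oxo-6-(propan-2-yl)-9-[(triethylsilyl)oxy]-1,3,5a,6,7,8,9,9a-octahydro-2-benzoxepine-4-carboxylate (acyl = acyl group of acid 28)
Product: 37 (5aS,6R,9S,9aS)-9-hydroxy-9-{[(2E)-2-(hydroxymethyl)-3-[(1R,6S)-3-(hydroxymethyl)-6-(propan-2-yl)cyclohex-2-en-1-yl]prop-2-enoyl]oxymethyl}-1-oxo-6-(propan-2-yl)-1,3,5a,6,7,8,9,9a-octahydro-2-benzoxepine-4-carboxylic acid (CNP0361406.5), via trimethylsilyl ester 36 (not isolated)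
Conditions: Me3SiOTf, 2,6-lutidine, CH2Cl2, 0 °C; then HF·pyridine, THF, 0 °C to rt
Reagents that add atoms: none
Why: Silyl triflate converts the tert-butyl ester into a silyl ester with loss of isobutene, and fluoride then cleaves the silyl ester and the three silyl ethers under mildly acidic conditions that should spare the lactone, the allylic ester and the allylic alcohols.

**Compound list**

1 | 2-[(tert-butyldimethylsilyl)oxy]-N-methoxy-N-methylacetamide | CON(C)C(=O)CO[Si](C)(C)C(C)(C)C | starting material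
2 | 1-[(tert-butyldimethylsilyl)oxy]but-3-en-2-one | C=CC(=O)CO[Si](C)(C)C(C)(C)C | intermediate
3 | 3-methylbutanal | CC(C)CC=O | starting material
4 | (2R)-6-[(tert-butyldimethylsilyl)oxy]-5-oxo-2-(propan-2-yl)hexanal | CC(C)[C@H](C=O)CCC(=O)CO[Si](C)(C)C(C)(C)C | intermediate
5 | tert-butyl(dimethyl){[(5R)-2-methylidene-5-(propan-2-yl)hept-6-en-1-yl]oxy}silane | CC(C)[C@H](C=C)CCC(=C)CO[Si](C)(C)C(C)(C)C | intermediate (not isolated)
6 | (5R)-2-methylidene-5-(propan-2-yl)hept-6-en-1-ol | CC(C)[C@H](C=C)CCC(=C)CO | intermediate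
7 | {(2S)-2-[(3R)-3-(propan-2-yl)pent-4-en-1-yl]oxiran-2-yl}methanol | CC(C)[C@H](C=C)CC[C@@]1(CO1)CO | intermediate
8 | (2R)-2-[(3R)-3-(propan-2-yl)pent-4-en-1-yl]oxirane-2-carbaldehyde | CC(C)[C@H](C=C)CC[C@@]1(CO1)C=O | intermediate
9 | 1-{(2R)-2-[(3R)-3-(propan-2-yl)pent-4-en-1-yl]oxiran-2-yl}prop-2-en-1-ol (both carbinol epimers) | CC(C)[C@H](C=C)CC[C@@]1(CO1)C(O)C=C | intermediate
10 | (3R,7R)-7-(propan-2-yl)-1-oxaspiro[2.6]non-5-en-4-ol (both C4 epimers) | CC(C)[C@@H]1C=CC(O)[C@]2(CO2)CC1 | intermediate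
11 | (3R,7R)-7-(propan-2-yl)-1-oxaspiro[2.6]non-5-en-4-one | CC(C)[C@@H]1C=CC(=O)[C@]2(CO2)CC1 | intermediate
12 | (3R,6R,7R)-6-ethenyl-7-(propan-2-yl)-1-oxaspiro[2.6]nonan-4-one | CC(C)[C@@H]1[C@@H](C=C)CC(=O)[C@]2(CO2)CC1 | intermediate
13 | tert-butyl 2-(hydroxymethyl)prop-2-enoate | C=C(CO)C(=O)OC(C)(C)C | starting material
14 | tert-butyl (2E)-2-(hydroxymethyl)-3-[(3R,6S,7R)-4-oxo-7-(propan-2-yl)-1-oxaspiro[2.6]nonan-6-yl]prop-2-enoate | CC(C)[C@@H]1[C@@H](/C=C(\CO)C(=O)OC(C)(C)C)CC(=O)[C@]2(CO2)CC1 | intermediate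
15 | methyl (triphenyl-λ5-phosphanylidene)acetate | COC(=O)C=P(c1ccccc1)(c1ccccc1)c1ccccc1 | starting material
16 | (chloromethoxy)tri(propan-2-yl)silane | ClCO[Si](C(C)C)(C(C)C)C(C)C | starting material
17 | [1-methoxy-1-oxo-3-{[tri(propan-2-yl)silyl]oxy}propan-2-yl](triphenyl)phosphonium chloride | COC(=O)C(CO[Si](C(C)C)(C(C)C)C(C)C)[P+](c1ccccc1)(c1ccccc1)c1ccccc1.[Cl-] | intermediate (not isolated)
18 | methyl 2-(triphenyl-λ5-phosphanylidene)-3-{[tri(propan-2-yl)silyl]oxy}propanoate | COC(=O)C(CO[Si](C(C)C)(C(C)C)C(C)C)=P(c1ccccc1)(c1ccccc1)c1ccccc1 | intermediate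
19 | (2E)-3-(4,4,5,5-tetramethyl-1,3,2-dioxaborolan-2-yl)prop-2-enal | O=C/C=C/B1OC(C)(C)C(C)(C)O1 | starting material
20 | methyl (2E,4E)-5-(4,4,5,5-tetramethyl-1,3,2-dioxaborolan-2-yl)-2-({[tri(propan-2-yl)silyl]oxy}methyl)penta-2,4-dienoate | COC(=O)/C(CO[Si](C(C)C)(C(C)C)C(C)C)=C/C=C/B1OC(C)(C)C(C)(C)O1 | intermediate
21 | 2-bromoprop-2-en-1-ol | OCC(Br)=C | starting material
22 | [(2-bromoprop-2-en-1-yl)oxy](tert-butyl)dimethylsilane | C=C(Br)CO[Si](C)(C)C(C)(C)C | intermediate
23 | methyl (2E,4E)-6-({[tert-butyl(dimethyl)silyl]oxy}methyl)-2-({[tri(propan-2-yl)silyl]oxy}methyl)hepta-2,4,6-trienoate | COC(=O)/C(CO[Si](C(C)C)(C(C)C)C(C)C)=C/C=C/C(=C)CO[Si](C)(C)C(C)(C)C | intermediate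
24 | but-3-en-2-one | CC(=O)C=C | starting material
25 | methyl (2E)-3-[(1R,6R)-6-acetyl-3-({[tert-butyl(dimethyl)silyl]oxy}methyl)cyclohex-2-en-1-yl]-2-({[tri(propan-2-yl)silyl]oxy}methyl)prop-2-enoate | COC(=O)/C(CO[Si](C(C)C)(C(C)C)C(C)C)=C/[C@H]1C=C(CO[Si](C)(C)C(C)(C)C)CC[C@H]1C(C)=O | intermediate
26 | methyl (2E)-3-[(1R,6R)-3-({[tert-butyl(dimethyl)silyl]oxy}methyl)-6-(prop-1-en-2-yl)cyclohex-2-en-1-yl]-2-({[tri(propan-2-yl)silyl]oxy}methyl)prop-2-enoate | COC(=O)/C(CO[Si](C(C)C)(C(C)C)C(C)C)=C/[C@H]1C=C(CO[Si](C)(C)C(C)(C)C)CC[C@H]1C(C)=C | intermediate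
27 | methyl (2E)-3-[(1R,6S)-3-({[tert-butyl(dimethyl)silyl]oxy}methyl)-6-(propan-2-yl)cyclohex-2-en-1-yl]-2-({[tri(propan-2-yl)silyl]oxy}methyl)prop-2-enoate | COC(=O)/C(CO[Si](C(C)C)(C(C)C)C(C)C)=C/[C@H]1C=C(CO[Si](C)(C)C(C)(C)C)CC[C@H]1C(C)C | intermediate
28 | (2E)-3-[(1R,6S)-3-({[tert-butyl(dimethyl)silyl]oxy}methyl)-6-(propan-2-yl)cyclohex-2-en-1-yl]-2-({[tri(propan-2-yl)silyl]oxy}methyl)prop-2-enoic acid | OC(=O)/C(CO[Si](C(C)C)(C(C)C)C(C)C)=C/[C@H]1C=C(CO[Si](C)(C)C(C)(C)C)CC[C@H]1C(C)C | intermediate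
29 | {(1R,4S,5R)-4-[(1E)-3-tert-butoxy-2-(hydroxymethyl)-3-oxoprop-1-en-1-yl]-1-hydroxy-2-oxo-5-(propan-2-yl)cycloheptyl}methyl ester of acid 28 | CC(C)[C@@H]1[C@@H](/C=C(\CO)C(=O)OC(C)(C)C)CC(=O)[C@](O)(COC(=O)/C(CO[Si](C(C)C)(C(C)C)C(C)C)=C/[C@H]2C=C(CO[Si](C)(C)C(C)(C)C)CC[C@H]2C(C)C)CC1 | intermediate
30 | {(1R,4S,5R)-4-[(1E)-3-tert-butoxy-3-oxo-2-{[(triethylsilyl)oxy]methyl}prop-1-en-1-yl]-2-oxo-5-(propan-2-yl)-1-[(triethylsilyl)oxy]cycloheptyl}methyl ester of acid 28 | CC(C)[C@@H]1[C@@H](/C=C(\CO[Si](CC)(CC)CC)C(=O)OC(C)(C)C)CC(=O)[C@](O[Si](CC)(CC)CC)(COC(=O)/C(CO[Si](C(C)C)(C(C)C)C(C)C)=C/[C@H]2C=C(CO[Si](C)(C)C(C)(C)C)CC[C@H]2C(C)C)CC1 | intermediate (not isolated)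
31 | {(1R,4S,5R)-4-[(1E)-3-tert-butoxy-2-(hydroxymethyl)-3-oxoprop-1-en-1-yl]-2-oxo-5-(propan-2-yl)-1-[(triethylsilyl)oxy]cycloheptyl}methyl ester of acid 28 | CC(C)[C@@H]1[C@@H](/C=C(\CO)C(=O)OC(C)(C)C)CC(=O)[C@](O[Si](CC)(CC)CC)(COC(=O)/C(CO[Si](C(C)C)(C(C)C)C(C)C)=C/[C@H]2C=C(CO[Si](C)(C)C(C)(C)C)CC[C@H]2C(C)C)CC1 | intermediate
32 | 3-(trifluoroacetyl) ketone of 31 with the primary hydroxyl as its trifluoroacetate (C3 epimers or enol) | CC(C)[C@@H]1[C@@H](/C=C(\COC(=O)C(F)(F)F)C(=O)OC(C)(C)C)C(C(=O)C(F)(F)F)C(=O)[C@](O[Si](CC)(CC)CC)(COC(=O)/C(CO[Si](C(C)C)(C(C)C)C(C)C)=C/[C@H]2C=C(CO[Si](C)(C)C(C)(C)C)CC[C@H]2C(C)C)CC1 | intermediate (not isolated)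
33 | {(1R,4S,5R)-4-[(1E)-3-tert-butoxy-2-(hydroxymethyl)-3-oxoprop-1-en-1-yl]-3-diazo-2-oxo-5-(propan-2-yl)-1-[(triethylsilyl)oxy]cycloheptyl}methyl ester of acid 28 | CC(C)[C@@H]1[C@@H](/C=C(\CO)C(=O)OC(C)(C)C)C(=[N+]=[N-])C(=O)[C@](O[Si](CC)(CC)CC)(COC(=O)/C(CO[Si](C(C)C)(C(C)C)C(C)C)=C/[C@H]2C=C(CO[Si](C)(C)C(C)(C)C)CC[C@H]2C(C)C)CC1 | intermediate
34 | ring-contracted ketene: cyclohexylidene ketene on C5, with the C4 silyl ether and acyloxymethyl group, the C6 hydroxymethyl-acrylate arm and the C1 isopropyl group | CC(C)[C@H]1CC[C@@](O[Si](CC)(CC)CC)(COC(=O)/C(CO[Si](C(C)C)(C(C)C)C(C)C)=C/[C@H]2C=C(CO[Si](C)(C)C(C)(C)C)CC[C@H]2C(C)C)C(=C=O)[C@@H]1/C=C(\CO)C(=O)OC(C)(C)C | intermediate (not isolated)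
35 | tert-butyl (5aS,6R,9S,9aS)-9-(acyloxymethyl)-1-oxo-6-(propan-2-yl)-9-[(triethylsilyl)oxy]-1,3,5a,6,7,8,9,9a-octahydro-2-benzoxepine-4-carboxylate (acyl = acyl group of acid 28) | CC(C)[C@H]1CC[C@@](O[Si](CC)(CC)CC)(COC(=O)/C(CO[Si](C(C)C)(C(C)C)C(C)C)=C/[C@H]2C=C(CO[Si](C)(C)C(C)(C)C)CC[C@H]2C(C)C)[C@H]2C(=O)OCC(C(=O)OC(C)(C)C)=C[C@H]12 | intermediate
36 | trimethylsilyl ester corresponding to tert-butyl ester 35 | CC(C)[C@H]1CC[C@@](O[Si](CC)(CC)CC)(COC(=O)/C(CO[Si](C(C)C)(C(C)C)C(C)C)=C/[C@H]2C=C(CO[Si](C)(C)C(C)(C)C)CC[C@H]2C(C)C)[C@H]2C(=O)OCC(C(=O)O[Si](C)(C)C)=C[C@H]12 | intermediate (not isolated)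
37 | (5aS,6R,9S,9aS)-9-hydroxy-9-{[(2E)-2-(hydroxymethyl)-3-[(1R,6S)-3-(hydroxymethyl)-6-(propan-2-yl)cyclohex-2-en-1-yl]prop-2-enoyl]oxymethyl}-1-oxo-6-(propan-2-yl)-1,3,5a,6,7,8,9,9a-octahydro-2-benzoxepine-4-carboxylic acid | CC(C)[C@H]1CC[C@@](O)(COC(=O)/C(=C/[C@H]2C=C(CO)CC[C@H]2C(C)C)CO)[C@H]2C(=O)OCC(C(=O)O)=C[C@H]12 | target

**Totals and risks**

Total step count: 23. Longest linear sequence: 15 steps (steps 1–10, then 19–23).

The three steps most likely to fail:

1. Step 22 (key step). The side-chain hydroxyl may capture the ketene too slowly, so that ketene dimerisation, capture by traces of water or a 1,2-hydride shift of the carbene from C6–H competes, and protonation at C5 may be unselective. The fallback sets out from 30, isolated instead of being desilylated. Diazo transfer as in step 21 should give the bis(triethylsilyl) diazo ketone F1. Irradiation at 365 nm in THF/H2O lets water trap the ketene and should give the ring-contracted trans carboxylic acid F2. PPTS in MeOH then frees the primary alcohol to the hydroxy acid F3. Yamaguchi lactonisation (2,4,6-trichlorobenzoyl chloride, Et3N, then 4-(dimethylamino)pyridine, toluene) closes the oxepinone, and the route is rejoined at 35.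

2. Step 10. Metathesis at the hindered, allylically branched vinyl group may be slower than homodimerisation of 13 and catalyst decay. The fallback sets out from 12. Ozonolysis (O3, CH2Cl2, −78 °C; PPh3) should give the aldehyde F4. In parallel, tert-butyl (triphenyl-λ5-phosphanylidene)acetate and 16 give, as in step 11, the phosphonium chloride F5 and from it the ylide F6. Wittig olefination of F4 with F6 (toluene, 60 °C) should give the triisopropylsilyl ether F7. Bu4NF buffered with AcOH removes the silyl group, and the route is rejoined at 14.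

3. Step 15. The strong Lewis acid may give poor facial or regiochemical control with the ester-conjugated triene, or cause its cationic oligomerisation. The fallback sets out from 23. Iminium-catalysed Diels–Alder reaction with acrolein (5-benzyl-2-tert-butyl-3-methylimidazolidin-4-one trifluoroacetate of the appropriate hand, MeCN/H2O, −20 °C) should give the cis aldehyde F8. CH3MgBr at −78 °C adds to the aldehyde in preference to the enoate and gives the carbinol F9. Dess–Martin oxidation then gives the methyl ketone, and the route is rejoined at 25.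

**Further compounds**

F1 | step 22 | bis(triethylsilyl) diazo ketone (33 with the primary hydroxyl as its triethylsilyl ether) | CC(C)[C@@H]1[C@@H](/C=C(\CO[Si](CC)(CC)CC)C(=O)OC(C)(C)C)C(=[N+]=[N-])C(=O)[C@](O[Si](CC)(CC)CC)(COC(=O)/C(CO[Si](C(C)C)(C(C)C)C(C)C)=C/[C@H]2C=C(CO[Si](C)(C)C(C)(C)C)CC[C@H]2C(C)C)CC1
F2 | step 22 | ring-contracted cyclohexanecarboxylic acid (C5 carboxyl trans to the C6 arm, primary hydroxyl as triethylsilyl ether) | CC(C)[C@H]1CC[C@@](O[Si](CC)(CC)CC)(COC(=O)/C(CO[Si](C(C)C)(C(C)C)C(C)C)=C/[C@H]2C=C(CO[Si](C)(C)C(C)(C)C)CC[C@H]2C(C)C)[C@@H](C(=O)O)[C@@H]1/C=C(\CO[Si](CC)(CC)CC)C(=O)OC(C)(C)C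
F3 | step 22 | hydroxy acid (F2 with the primary hydroxyl free) | CC(C)[C@H]1CC[C@@](O[Si](CC)(CC)CC)(COC(=O)/C(CO[Si](C(C)C)(C(C)C)C(C)C)=C/[C@H]2C=C(CO[Si](C)(C)C(C)(C)C)CC[C@H]2C(C)C)[C@@H](C(=O)O)[C@@H]1/C=C(\CO)C(=O)OC(C)(C)C
F4 | step 10 | (3R,6S,7R)-4-oxo-7-(propan-2-yl)-1-oxaspiro[2.6]nonane-6-carbaldehyde (formyl group trans to isopropyl) | CC(C)[C@@H]1[C@@H](C=O)CC(=O)[C@]2(CO2)CC1
F5 | step 10 | [1-tert-butoxy-1-oxo-3-{[tri(propan-2-yl)silyl]oxy}propan-2-yl](triphenyl)phosphonium chloride | CC(C)(C)OC(=O)C(CO[Si](C(C)C)(C(C)C)C(C)C)[P+](c1ccccc1)(c1ccccc1)c1ccccc1.[Cl-]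
F6 | step 10 | tert-butyl 2-(triphenyl-λ5-phosphanylidene)-3-{[tri(propan-2-yl)silyl]oxy}propanoate | CC(C)(C)OC(=O)C(CO[Si](C(C)C)(C(C)C)C(C)C)=P(c1ccccc1)(c1ccccc1)c1ccccc1
F7 | step 10 | triisopropylsilyl ether of 14 | CC(C)[C@@H]1[C@@H](/C=C(\CO[Si](C(C)C)(C(C)C)C(C)C)C(=O)OC(C)(C)C)CC(=O)[C@]2(CO2)CC1
F8 | step 15 | methyl (2E)-3-[(1R,6R)-3-({[tert-butyl(dimethyl)silyl]oxy}methyl)-6-formylcyclohex-2-en-1-yl]-2-({[tri(propan-2-yl)silyl]oxy}methyl)prop-2-enoate (formyl cis to the arm) | COC(=O)/C(CO[Si](C(C)C)(C(C)C)C(C)C)=C/[C@H]1C=C(CO[Si](C)(C)C(C)(C)C)CC[C@H]1C=O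
F9 | step 15 | methyl (2E)-3-[(1R,6R)-3-({[tert-butyl(dimethyl)silyl]oxy}methyl)-6-(1-hydroxyethyl)cyclohex-2-en-1-yl]-2-({[tri(propan-2-yl)silyl]oxy}methyl)prop-2-enoate (both carbinol epimers) | COC(=O)/C(CO[Si](C(C)C)(C(C)C)C(C)C)=C/[C@H]1C=C(CO[Si](C)(C)C(C)(C)C)CC[C@H]1C(C)O
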